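**Plan**

1. Lactone ring numbering used here: O1, C2 (C=O), C3, C4, C5, C6, C7 (bears Me and the ketone). The retrosynthesis cuts, in order: the enoate C=C that carries CO2Me (opens the 14-membered carbocycle), the lactone C2–O1 bond, and then both C–C bonds around the C5–C6 ethano unit (C4–C5 and C6–C7) in one operation.
2. Enabling feature: C7 is the oxygen-bearing α-carbon of a lactic acid unit (enolizable) and C4 can be an aldehyde carbon. C5–C6 can therefore be delivered as vinyltriphenylphosphonium bromide, acceptor at C6 and ylide at C5 (conjugate addition, then Wittig).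
3. Forward order: the aldehyde half (Red-Al/I2, B-alkyl Suzuki, α-methylenation), the lactate dioxolanone and the C2 salt are joined to an open chain in step 8. The lactone ring is closed in step 12 and the carbocycle last, in step 17 (intramolecular Still–Gennari olefination).
4. Helpers and their removal: tert-butyl acetal (step 10); exocyclic methylene as latent C2 carboxyl (steps 9 and 11); the C4=C5 alkene moved into conjugation as C3=C4 (step 12); Weinreb amide (step 13); TBS ether (step 15).
5. Stereochemistry: the only stereocentre (C7, S) comes from (R)-lactic acid by self-regeneration of the stereocentre through the cis-dioxolanone. Alkene geometry comes from the (Z)-iodide and stereoretentive coupling, from the Still–Gennari reagent, and from the ring (C3=C4).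

Key step: step 8

Remark: C3 (created in step 9) and the phosphonate-bearing carbon (created in step 14) are carried as diastereomer mixtures, because both become sp2 carbons later (steps 12 and 17).

**Route**

Step 1
Reactants: 1 3-methylbut-1-yne; 2 formaldehyde (as paraformaldehyde)
Product: 4 4-methylpent-2-yn-1-ol, via lithium acetylide 3 (not isolated)
Conditions: n-BuLi, THF, −78 °C; then (CH2O)n, −78 °C → rt
Reagents that add atoms: none
Why: Addition of a lithium acetylide to formaldehyde (alkyne hydroxymethylation) should give the propargylic alcohol; no stereocentre is formed.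

Step 2
Reactants: 4 4-methylpent-2-yn-1-ol
Product: 6 (Z)-3-iodo-4-methylpent-2-en-1-ol, via alkenylalanate 5 (not isolated)
Conditions: NaAlH2(OCH2CH2OMe)2 (Red-Al), THF, 0 °C → rt; then I2, THF, −78 °C
Reagents that add atoms: iodine, II
Why: Alkoxide-directed trans-hydroalumination of the propargylic alcohol followed by iodinolysis with retention should place iodine at C3 cis to CH2OH, which fixes the trisubstituted alkene geometry.

Step 3
Reactants: 6 (Z)-3-iodo-4-methylpent-2-en-1-ol
Product: 7 tert-butyl{[(Z)-3-iodo-4-methylpent-2-en-1-yl]oxy}dimethylsilane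
Conditions: TBSCl, imidazole, CH2Cl2, 0 °C → rt
Reagents that add atoms: tert-butyldimethylsilyl chloride, CC(C)(C)[Si](C)(C)Cl
Why: Standard silylation of a primary allylic alcohol masks the future enal carbon until step 15.

Step 4
Reactants: 8 4,4-diethoxybut-1-ene; 7 tert-butyl{[(Z)-3-iodo-4-methylpent-2-en-1-yl]oxy}dimethylsilane
Product: 10 tert-butyl{[(2E)-7,7-diethoxy-3-(propan-2-yl)hept-2-en-1-yl]oxy}dimethylsilane, via alkylborane 9 (not isolated)
Conditions: 9-BBN, THF, 0 °C → rt; then 7, Pd(dppf)Cl2, AsPh3, Cs2CO3, DMF/THF/H2O, rt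
Reagents that add atoms: none
Why: B-alkyl Suzuki–Miyaura coupling of the 9-BBN adduct of the terminal alkene with the alkenyl iodide should proceed with retention of alkene geometry, so the new CH2 chain ends up cis to CH2OTBS (E by the sequence rule).

Step 5
Reactants: 10 tert-butyl{[(2E)-7,7-diethoxy-3-(propan-2-yl)hept-2-en-1-yl]oxy}dimethylsilane
Product: 11 (5E)-7-[(tert-butyldimethylsilyl)oxy]-5-(propan-2-yl)hept-5-enal
Conditions: PPTS (cat.), acetone/H2O, rt
Reagents that add atoms: water, O
Why: Mild acid-catalysed acetal hydrolysis should release the aldehyde while the primary TBS ether survives.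

Step 6
Reactants: 11 (5E)-7-[(tert-butyldimethylsilyl)oxy]-5-(propan-2-yl)hept-5-enal; 2 formaldehyde (37% aqueous)
Product: 12 (5E)-7-[(tert-butyldimethylsilyl)oxy]-2-methylidene-5-(propan-2-yl)hept-5-enal
Conditions: 37% aq. CH2O, pyrrolidine (cat.), EtCO2H (cat.), iPrOH, 45 °C
Reagents that add atoms: none
Why: Amine-catalysed Mannich condensation–elimination (α-methylenation of an aldehyde) should install the exocyclic methylene that later becomes the lactone carbonyl carbon C2.

Step 7
Reactants: 13 (R)-lactic acid; 14 pivalaldehyde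
Product: 15 (2R,5R)-2-tert-butyl-5-methyl-1,3-dioxolan-4-one
Conditions: TsOH (cat.), pentane, reflux, Dean–Stark; crystallization of the cis isomer
Reagents that add atoms: none
Why: Acid-catalysed acetalization (Seebach dioxolanone) should favour the cis isomer, whose acetal carbon stores the lactate chirality for step 8.

Step 8
Reactants: 15 (2R,5R)-2-tert-butyl-5-methyl-1,3-dioxolan-4-one; 16 vinyltriphenylphosphonium bromide; 12 (5E)-7-[(tert-butyldimethylsilyl)oxy]-2-methylidene-5-(propan-2-yl)hept-5-enal
Product: 19 (2R,5S)-2-tert-butyl-5-{(2Z,7E)-9-[(tert-butyldimethylsilyl)oxy]-4-methylidene-7-(propan-2-yl)nona-2,7-dien-1-yl}-5-methyl-1,3-dioxolan-4-one, via potassium enolate 17 (not isolated), via phosphorus ylide 18 (not isolated)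
Conditions: KN(SiMe3)2, THF, −78 °C; 16, −78 → −40 °C; then 12, −78 °C → rt
Reagents that add atoms: none
Why: Tandem conjugate addition–Wittig olefination: enolate 17 adds to the β-carbon of vinylphosphonium salt 16 (C6–C7 bond), and the resulting non-stabilized ylide 18, which has no internal trap because attack on the dioxolanone carbonyl would need a four-membered ring, olefinates aldehyde 12 (C4=C5 bond). The closest known reaction type is the addition of enolates or cuprates to vinyltriphenylphosphonium bromide followed by Wittig reaction with an added aldehyde (three-component Schweizer-type reaction). No ring is closed; the step joins the two halves of the target through the two-carbon unit. The quaternary stereocentre C7 is controlled by the tert-butyl group on the acetal carbon, which shields one face of the planar enolate so that the electrophile enters trans to it and replaces the lactate hydrogen with retention; the Z geometry of C4=C5 should follow from kinetic oxaphosphetane formation of the non-stabilized ylide under lithium-free conditions. The step needs complete consumption of the enolate before the aldehyde arrives, secured by a slight excess of 16 (inert toward 12), and 1,2- rather than 1,4-attack of the ylide on the 2-methylene aldehyde, which is the normal course for phosphorus ylides.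

Step 9
Reactants: 19 key-step diene (dioxolanone)
Product: 21 (2R,5S)-2-tert-butyl-5-{(2Z,7E)-9-[(tert-butyldimethylsilyl)oxy]-4-(hydroxymethyl)-7-(propan-2-yl)nona-2,7-dien-1-yl}-5-methyl-1,3-dioxolan-4-one, via alkylborane 20 (not isolated)
Conditions: 9-BBN, THF, 0 °C → rt; then H2O2, pH 7 phosphate buffer, 0 °C
Reagents that add atoms: hydrogen peroxide, OO
Why: Anti-Markovnikov hydroboration–oxidation with 9-BBN should select the 1,1-disubstituted terminal alkene over the cis-disubstituted and trisubstituted ones; the new C3 stereocentre forms without control and is erased in step 12.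

Step 10
Reactants: 21 primary alcohol (dioxolanone)
Product: 22 (2S,4Z,9E)-11-[(tert-butyldimethylsilyl)oxy]-2-hydroxy-6-(hydroxymethyl)-N-methoxy-N,2-dimethyl-9-(propan-2-yl)undeca-4,9-dienamide
Conditions: MeNH(OMe)·HCl, iPrMgCl, THF, −20 → 0 °C
Reagents that add atoms: N,O-dimethylhydroxylamine hydrochloride, CNOC.Cl
Why: Aminolysis of the activated dioxolanone carbonyl by the magnesium amide (Weinreb amide formation) should release pivalaldehyde and the tertiary hydroxyl without touching the quaternary stereocentre.

Step 11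
Reactants: 22 dihydroxy Weinreb amide
Product: 23 (3Z,6S)-2-{(3E)-5-[(tert-butyldimethylsilyl)oxy]-3-(propan-2-yl)pent-3-en-1-yl}-6-hydroxy-7-[methoxy(methyl)amino]-6-methyl-7-oxohept-3-enoic acid
Conditions: TEMPO (cat.), NaClO2, NaOCl (cat.), MeCN/phosphate buffer (pH 6.7), 35 °C
Reagents that add atoms: sodium chlorite, [Na+].[O-]Cl=O
Why: TEMPO/chlorite oxidation (Zhao protocol) should convert the primary alcohol to the carboxylic acid in the presence of the tertiary alcohol, the alkenes and the silyl ether.

Step 12
Reactants: 23 hydroxy acid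
Product: 25 (7S)-3-{(3E)-5-[(tert-butyldimethylsilyl)oxy]-3-(propan-2-yl)pent-3-en-1-yl}-N-methoxy-N,7-dimethyl-2-oxo-2,5,6,7-tetrahydrooxepine-7-carboxamide, via β,γ-unsaturated lactone 24 (not isolated)
Conditions: MNBA, DMAP, Et3N, CH2Cl2 (high dilution), rt; then DBU, rt
Reagents that add atoms: none
Why: Shiina lactonization should close the seven-membered ring (the cis C4=C5 alkene holds acid and tertiary hydroxyl close), and base-mediated alkene conjugation via the dienolate should then move the double bond to C3=C4, which removes the uncontrolled C3 stereocentre; the ketone is deliberately still an amide so that the dienolate has no reactive carbonyl nearby.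

Step 13
Reactants: 25 conjugated lactone Weinreb amide; 26 vinylmagnesium bromide
Product: 27 (7S)-3-{(3E)-5-[(tert-butyldimethylsilyl)oxy]-3-(propan-2-yl)pent-3-en-1-yl}-7-methyl-7-(prop-2-enoyl)-6,7-dihydrooxepin-2(5H)-one
Conditions: CH2=CHMgBr, THF, −78 → −40 °C; cold aq. NH4Cl
Reagents that add atoms: none
Why: Weinreb ketone synthesis should stop at the chelated tetrahedral adduct and give the vinyl ketone; the conjugated, α-substituted lactone with a tertiary alkoxy group should be the less reactive carbonyl at low temperature.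

Step 14
Reactants: 27 vinyl ketone; 28 methyl bis(2,2,2-trifluoroethyl)phosphonoacetate
Product: 29 methyl 2-[bis(2,2,2-trifluoroethoxy)phosphoryl]-5-oxo-5-[(7S)-7-methyl-2-oxo-3-{(3E)-5-[(tert-butyldimethylsilyl)oxy]-3-(propan-2-yl)pent-3-en-1-yl}-2,5,6,7-tetrahydrooxepin-7-yl]pentanoate
Conditions: Cs2CO3 (cat.), THF, 0 °C
Reagents that add atoms: none
Why: Michael addition of the acidic phosphonoacetate to the enone under weak base should build the remaining three-carbon link without deprotonating the lactone; the new phosphonate-bearing stereocentre is uncontrolled and is erased in step 17.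

Step 15
Reactants: 29 silyl ether phosphonate
Product: 30 the corresponding primary allylic alcohol (TBS removed)
Conditions: HF·pyridine, pyridine, THF, 0 °C
Reagents that add atoms: none
Why: Buffered fluoride desilylation should free the allylic alcohol without base-sensitive side reactions at the phosphonate or lactone.

Step 16
Reactants: 30 allylic alcohol
Product: 31 the corresponding enal (aldehyde cis to the ring-bound CH2 and trans to isopropyl)
Conditions: MnO2, CH2Cl2, rt
Reagents that add atoms: none
Why: Allylic oxidation with MnO2 should give the enal with the alkene geometry retained, and this geometry is also expected to be the more stable one.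

Step 17
Reactants: 31 enal phosphonate
Product: 32 ketoemblide
Conditions: KN(SiMe3)2, 18-crown-6, THF, −78 °C, slow addition (high dilution)
Reagents that add atoms: none
Why: Intramolecular Still–Gennari Horner–Wadsworth–Emmons olefination should close the 14-membered carbocycle and give the Z-enoate (CO2Me cis to the diene carbon), since only the phosphonate C–H is deprotonated by one equivalent of base and the trifluoroethyl phosphonate eliminates under kinetic control.

**Compound list**

1 | 3-methylbut-1-yne | CC(C)C#C | starting material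
2 | formaldehyde (paraformaldehyde in step 1, 37% aqueous solution in step 6) | C=O | starting material
3 | lithium 3-methylbut-1-yn-1-ide | [Li+].CC(C)C#[C-] | intermediate (not isolated)
4 | 4-methylpent-2-yn-1-ol | CC(C)C#CCO | intermediate
5 | sodium cyclic alkenylalanate from 4 (Al on C3, alkoxide bound to Al, two 2-methoxyethoxy ligands) | [Na+].CC(C)C1=CCO[Al-]1(OCCOC)OCCOC | intermediate (not isolated)
6 | (Z)-3-iodo-4-methylpent-2-en-1-ol | OC/C=C(\I)C(C)C | intermediate
7 | tert-butyl{[(Z)-3-iodo-4-methylpent-2-en-1-yl]oxy}dimethylsilane | CC(C)(C)[Si](C)(C)OC/C=C(\I)C(C)C | intermediate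
8 | 4,4-diethoxybut-1-ene | C=CCC(OCC)OCC | starting material
9 | 9-(4,4-diethoxybutyl)-9-borabicyclo[3.3.1]nonane | CCOC(CCCB1C2CCCC1CCC2)OCC | intermediate (not isolated)
10 | tert-butyl{[(2E)-7,7-diethoxy-3-(propan-2-yl)hept-2-en-1-yl]oxy}dimethylsilane | CCOC(CCC/C(C(C)C)=C\CO[Si](C)(C)C(C)(C)C)OCC | intermediate
11 | (5E)-7-[(tert-butyldimethylsilyl)oxy]-5-(propan-2-yl)hept-5-enal | O=CCCC/C(C(C)C)=C\CO[Si](C)(C)C(C)(C)C | intermediate
12 | (5E)-7-[(tert-butyldimethylsilyl)oxy]-2-methylidene-5-(propan-2-yl)hept-5-enal | C=C(C=O)CC/C(C(C)C)=C\CO[Si](C)(C)C(C)(C)C | intermediate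
13 | (R)-lactic acid | C[C@@H](O)C(=O)O | starting material
14 | pivalaldehyde | CC(C)(C)C=O | starting material
15 | (2R,5R)-2-tert-butyl-5-methyl-1,3-dioxolan-4-one (cis) | C[C@H]1O[C@@H](C(C)(C)C)OC1=O | intermediate
16 | vinyltriphenylphosphonium bromide | C=C[P+](c1ccccc1)(c1ccccc1)c1ccccc1.[Br-] | starting material
17 | potassium (2R)-2-tert-butyl-5-methyl-1,3-dioxol-4-olate | CC1=C([O-])O[C@H](C(C)(C)C)O1.[K+] | intermediate (not isolated)
18 | (2R,5S)-2-tert-butyl-5-methyl-5-[3-(triphenyl-λ5-phosphanylidene)propyl]-1,3-dioxolan-4-one | C[C@@]1(CC=P(c2ccccc2)(c2ccccc2)c2ccccc2)O[C@@H](C(C)(C)C)OC1=O | intermediate (not isolated)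
19 | (2R,5S)-2-tert-butyl-5-{(2Z,7E)-9-[(tert-butyldimethylsilyl)oxy]-4-methylidene-7-(propan-2-yl)nona-2,7-dien-1-yl}-5-methyl-1,3-dioxolan-4-one | C[C@@]1(C/C=C\C(=C)CC/C(C(C)C)=C\CO[Si](C)(C)C(C)(C)C)O[C@@H](C(C)(C)C)OC1=O | intermediate
20 | 9-BBN adduct of 19 at the exocyclic methylene carbon (C3 epimers) | C[C@@]1(C/C=C\C(CB2C3CCCC2CCC3)CC/C(C(C)C)=C\CO[Si](C)(C)C(C)(C)C)O[C@@H](C(C)(C)C)OC1=O | intermediate (not isolated)
21 | (2R,5S)-2-tert-butyl-5-{(2Z,7E)-9-[(tert-butyldimethylsilyl)oxy]-4-(hydroxymethyl)-7-(propan-2-yl)nona-2,7-dien-1-yl}-5-methyl-1,3-dioxolan-4-one (C4' epimers) | C[C@@]1(C/C=C\C(CO)CC/C(C(C)C)=C\CO[Si](C)(C)C(C)(C)C)O[C@@H](C(C)(C)C)OC1=O | intermediate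
22 | (2S,4Z,9E)-11-[(tert-butyldimethylsilyl)oxy]-2-hydroxy-6-(hydroxymethyl)-N-methoxy-N,2-dimethyl-9-(propan-2-yl)undeca-4,9-dienamide (C6 epimers) | CON(C)C(=O)[C@@](C)(O)C/C=C\C(CO)CC/C(C(C)C)=C\CO[Si](C)(C)C(C)(C)C | intermediate
23 | (3Z,6S)-2-{(3E)-5-[(tert-butyldimethylsilyl)oxy]-3-(propan-2-yl)pent-3-en-1-yl}-6-hydroxy-7-[methoxy(methyl)amino]-6-methyl-7-oxohept-3-enoic acid (C2 epimers) | CON(C)C(=O)[C@@](C)(O)C/C=C\C(CC/C(C(C)C)=C\CO[Si](C)(C)C(C)(C)C)C(=O)O | intermediate
24 | (7S)-3-{(3E)-5-[(tert-butyldimethylsilyl)oxy]-3-(propan-2-yl)pent-3-en-1-yl}-N-methoxy-N,7-dimethyl-2-oxo-2,3,6,7-tetrahydrooxepine-7-carboxamide (C3 epimers, cis C4=C5) | CON(C)C(=O)[C@]1(C)C/C=C\C(CC/C(C(C)C)=C\CO[Si](C)(C)C(C)(C)C)C(=O)O1 | intermediate (not isolated)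
25 | (7S)-3-{(3E)-5-[(tert-butyldimethylsilyl)oxy]-3-(propan-2-yl)pent-3-en-1-yl}-N-methoxy-N,7-dimethyl-2-oxo-2,5,6,7-tetrahydrooxepine-7-carboxamide | CON(C)C(=O)[C@]1(C)CCC=C(CC/C(C(C)C)=C\CO[Si](C)(C)C(C)(C)C)C(=O)O1 | intermediate
26 | vinylmagnesium bromide | C=C[Mg]Br | starting material
27 | (7S)-3-{(3E)-5-[(tert-butyldimethylsilyl)oxy]-3-(propan-2-yl)pent-3-en-1-yl}-7-methyl-7-(prop-2-enoyl)-6,7-dihydrooxepin-2(5H)-one | C=CC(=O)[C@]1(C)CCC=C(CC/C(C(C)C)=C\CO[Si](C)(C)C(C)(C)C)C(=O)O1 | intermediate
28 | methyl bis(2,2,2-trifluoroethyl)phosphonoacetate | COC(=O)CP(=O)(OCC(F)(F)F)OCC(F)(F)F | starting material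
29 | Michael adduct: methyl 2-[bis(2,2,2-trifluoroethoxy)phosphoryl]-5-oxo-5-[(7S)-lactone-7-yl]pentanoate with the TBS-protected side chain on C3 (phosphonate-carbon epimers) | COC(=O)C(CCC(=O)[C@]1(C)CCC=C(CC/C(C(C)C)=C\CO[Si](C)(C)C(C)(C)C)C(=O)O1)P(=O)(OCC(F)(F)F)OCC(F)(F)F | intermediate
30 | allylic alcohol from 29 (TBS removed) | COC(=O)C(CCC(=O)[C@]1(C)CCC=C(CC/C(C(C)C)=C\CO)C(=O)O1)P(=O)(OCC(F)(F)F)OCC(F)(F)F | intermediate
31 | enal from 30 | COC(=O)C(CCC(=O)[C@]1(C)CCC=C(CC/C(C(C)C)=C\C=O)C(=O)O1)P(=O)(OCC(F)(F)F)OCC(F)(F)F | intermediate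
32 | ketoemblide | COC(=O)/C1=C\C=C(\C(C)C)CCC2=CCC[C@](C)(OC2=O)C(=O)CC1 | target

**Step count and risks**

Total step count: 17. Longest linear sequence: 16 steps (steps 1–6 and 8–17); step 7 is a one-step branch.

Steps most likely to fail:

Step 8. The dioxolanone enolate may decompose before it adds to the sparingly soluble phosphonium salt, or unreacted enolate may attack the aldehyde; the Z selectivity of the Wittig stage may also be eroded. The fallback forms the two bonds one after the other by known chemistry. It sets out from 15: enolate 17 (KN(SiMe3)2, THF, −78 °C) would be alkylated with 2-bromoethyl trifluoromethanesulfonate to give (2R,5S)-5-(2-bromoethyl)-2-tert-butyl-5-methyl-1,3-dioxolan-4-one F1, again trans to the tert-butyl group. Heating with PPh3 in MeCN should give the phosphonium salt [2-((2R,4S)-2-tert-butyl-4-methyl-5-oxo-1,3-dioxolan-4-yl)ethyl]triphenylphosphonium bromide F2. Deprotonation with KN(SiMe3)2 at −78 °C gives ylide 18 free of other nucleophiles, and Wittig reaction with 12 returns to the route at 19.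

Step 12. Acylation of the hindered tertiary hydroxyl may be slow, so that intermolecular esterification and isomerization of the activated acid to an E-configured conjugated acyl species (which cannot cyclize) outrun ring closure. The fallback replaces acyl transfer by addition of the alcohol to a ketene, which is far less sensitive to hindrance. It sets out from 23: 1-chloro-N,N,2-trimethylprop-1-en-1-amine (CH2Cl2, 0 °C) should give the acid chloride of 23, F3. Slow addition of F3 to Et3N in toluene at 80 °C under high dilution should generate the vinylketene F4, which is trapped by the tertiary hydroxyl to give 24; the amine present (or added DBU) brings the alkene into conjugation, and the fallback returns to the route at 25.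

Step 13. The Grignard reagent may add to the lactone carbonyl or deprotonate C5 of the lactone instead of attacking the hindered Weinreb amide. The fallback reaches the ketone through the aldehyde oxidation level. It sets out from 25: Cp2Zr(H)Cl (THF, rt) should reduce the Weinreb amide selectively to the aldehyde (7S)-7-formyl lactone F5. Vinylmagnesium bromide 26 at −78 °C then adds to the aldehyde, by far the most reactive carbonyl, to give the allylic alcohol F6 as an epimer mixture. Dess–Martin periodinane (CH2Cl2, rt) oxidizes F6, and the fallback returns to the route at 27.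

**Further compounds**

F1 | step 8 | (2R,5S)-5-(2-bromoethyl)-2-tert-butyl-5-methyl-1,3-dioxolan-4-one | C[C@@]1(CCBr)O[C@@H](C(C)(C)C)OC1=O
F2 | step 8 | [2-((2R,4S)-2-tert-butyl-4-methyl-5-oxo-1,3-dioxolan-4-yl)ethyl]triphenylphosphonium bromide | C[C@@]1(CC[P+](c2ccccc2)(c2ccccc2)c2ccccc2)O[C@@H](C(C)(C)C)OC1=O.[Br-]
F3 | step 12 | acid chloride of 23 | CON(C)C(=O)[C@@](C)(O)C/C=C\C(CC/C(C(C)C)=C\CO[Si](C)(C)C(C)(C)C)C(=O)Cl
F4 | step 12 | vinylketene from F3 | CON(C)C(=O)[C@@](C)(O)C/C=C\C(CC/C(C(C)C)=C\CO[Si](C)(C)C(C)(C)C)=C=O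
F5 | step 13 | (7S)-7-formyl-7-methyl-3-{(3E)-5-[(tert-butyldimethylsilyl)oxy]-3-(propan-2-yl)pent-3-en-1-yl}-6,7-dihydrooxepin-2(5H)-one | O=C[C@]1(C)CCC=C(CC/C(C(C)C)=C\CO[Si](C)(C)C(C)(C)C)C(=O)O1
F6 | step 13 | (7S)-7-(1-hydroxyprop-2-en-1-yl)-7-methyl-3-{(3E)-5-[(tert-butyldimethylsilyl)oxy]-3-(propan-2-yl)pent-3-en-1-yl}-6,7-dihydrooxepin-2(5H)-one (carbinol epimers) | C=CC(O)[C@]1(C)CCC=C(CC/C(C(C)C)=C\CO[Si](C)(C)C(C)(C)C)C(=O)O1
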